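The data were generated by integration from invented constants; scatter was added.

1. I started from a small charge of J: a charge below what the solid gives up during the feed leaves no solid at its end. So I held two amounts against each other, the charge and that loss.

| flask | J | D | remark | time |
|---|---|---|---|---|
| Saturday's | 20 mM | 0.60 equiv (fed, over 30 min) | run made earlier |  |
| Thursday's | 20 mM | 0.90 equiv (fed, over 30 min) | run made earlier |  |
| Sunday's | 40 mM | 1.2 equiv (fed, over 30 min) | run made earlier |  |
| flask | 20 mM | 1.20 equiv (fed, over 30 min) |  | 30 min |

- Saturday's (time / min: J / %, X / %): 2.50: 95.0, 0; 8.00: 86.3, 0; 15.0: 77.4, 0.2; 20.0: 71.0, 0.4; 30.0: 62.6, 4.2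
- Thursday's (time / min: J / %, X / %): 2.50: 95.7, 0.1; 5.00: 90.3, 0.1; 8.00: 85.8, 0; 15.0: 77.4, 1.7; 30.0: 60.8, 6.0
- Sunday's (time / min: J / %, X / %): 2.50: 97.4, 0.3; 8.00: 92.4, 1.0; 15.0: 88.6, 0.8; 20.0: 84.6, 2.1; 30.0: 79.0, 4.8

(scatter of a reading: 0.5 percentage points)

* amount of J at 30 min, in percent of the J charged (only what is still solid)
* amount of X at 30 min, in percent of the J charged
* amount of E at 30 min, in percent of the J charged
* amount of Q at 30 min, in percent of the J charged

- as a solid, counted per litre of solution: J
- at the start none of J is in solution

2. By 30.0 min the solid had lost 7.48 mM on Saturday, 7.84 mM on Thursday and 8.40 mM on Sunday. Between Saturday and Sunday two settings changed: the charge went from 20 mM to 40 mM, and the feed rose from 0.400 mM/min to 1.60 mM/min, a factor of 4.00, but the loss rose by a factor of 1.12.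

3. I took the mean of these readings, 7.91 mM, and called it the dissolving allowance: the mass-transfer figure for the J that leaves the solid during a feed of 30 min.

4. The flask's feed of 0.800 mM/min lies inside the range tried. Its charge of 20 mM exceeds the allowance, so I reckoned 60.5 % of the J still solid at 30 min.

5. The forecast gave 60 % for J, 7 % for X, 3 % for E and 2 % for Q, holding that “Dissolution is therefore surface- or saturation-limited”. My figure for J stands 0.50 percentage points above its figure.

6. The flask gave 60.3 % for J, 6.60 % for X, 4.09 % for E and 1.21 % for Q.

    Z + D → X (k = 0.0160 /M/s)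
    Z + D → E (k = 0.00930 /M/s)
    D + X → Q (k = 0.0150 /M/s)
    D + E → Q (k = 0.00760 /M/s)
    J ⇌ Z, rate k5*(cs5 - [Z]) while solid is left; crystals form when [Z] > cs5 (solubility = 11.0 mM, k = 6.10 × 10⁻⁴ /s)

7. In the flask the solid had given up 7.94 mM by 30 min, against the allowance of 7.91 mM. I set the same reckoning on the neighbouring flask, charged with 5.0 mM of J at the same equivalents and feed time. There the allowance exceeded the charge by a factor of 1.58, which gives no solid at the end, although that flask's feed of 0.200 mM/min lay below the range tried. That flask ended with 0 % of its J as solid and 89.0 % as Z, the dissolved and unreacted substrate.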